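(The data were generated by integration for substances that don't exist, and the scatter is random.)

In the earlier runs a small charge of substrate topped out lower than a large one: Monday's run at 0.025 M reached a highest reading of 20.6%, Thursday's run at 0.10 M reached 25.2%, and Saturday's run at 0.050 M lay between at 23.7%. Two chemists disagree on what this means for a tank and a closed flask.

| flask | substrate | remark | time |
|---|---|---|---|
| Saturday's | 0.050 M | run made earlier |  |
| Monday's | 0.025 M | run made earlier |  |
| Thursday's | 0.10 M | run made earlier |  |
| larch | 0.050 M | one stirred flow tank at steady state, fed with the mixture as stated, mean residence time 6.0 h |  |
| oak | 0.050 M | a closed flask charged with all of it at once and left for 6.0 h | 6.0 h |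

| Saturday's: time / h | Saturday's: target / % | Monday's: time / h | Monday's: target / % | Thursday's: time / h | Thursday's: target / % |
|---|---|---|---|---|---|
| 0.667 | 19.8 | 0.667 | 18.9 | 1.33 | 25.2 |
| 1.33 | 22.2 | 2.00 | 20.6 | 3.00 | 25.2 |
| 2.00 | 23.7 | 3.00 | 18.4 | 4.00 | 23.7 |
| 3.00 | 21.9 | 5.00 | 15.8 | 6.00 | 23.1 |
| 4.00 | 20.8 | 8.00 | 14.9 | 8.00 | 19.6 |

(scatter of a reading: 1 percentage point)

- the stated concentrations are those of everything mixed, before any reaction; amounts are the same in each set-up
- what was read earlier has a scatter of 1 percentage point, one standard deviation
- the earlier runs were made in a closed, stirred flask
- a reading or a percentage of target counts all its forms, free or not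

* the set-up with the highest amount of target at the outlet or at the end, in percent of the substrate put in ("none" if the first two lie within 2 percentage points) (larch / oak / none)
* amount of target at the outlet or at the end, in percent of the substrate put in, larch
* amount of target at the outlet or at the end, in percent of the substrate put in, oak

The first chemist takes these readings as a concentration effect, “selectivity favours high substrate concentration”. For the larch tank he expects a low level of substrate and so a poor yield. This view gives the forecast: larch 11%, oak 19%, best oak.

The second chemist, whose reckoning this is, looks at ages instead. If the steps are first order, a tank's outlet is the closed-flask curve averaged over exit ages (the residence-time distribution). Saturday's first reading comes early beside larch's mean residence time of 6.0 h, and 10.5% of larch's outflow leaves younger than that reading's 0.667 h. He counts this young part at 9.90%, the mean of zero and the first reading, and the older part at Saturday's last reading, 20.8%. The result is the age-weighted level, 19.7%. The highest readings differ with charge, so the steps may not be strictly first order, and this level is approximate. It differs from the forecast's larch figure, and it stands 0.70 percentage points from the forecast's oak figure, less than the margin of 2 points. His answer is therefore "none".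

The simulation gives larch 19.5% and oak 19.0%, which lie within the margin, so the answer is none.

    substrate ⇌ target (K = 0.710, k = 0.0160 min⁻¹)
    substrate ⇌ isomer of the product (K = 3.00, k = 0.00980 min⁻¹)
    substrate ⇌ third isomer (K = 0.770, k = 0.0180 min⁻¹)
    substrate ⇌ dormant form (K = 0.740, k = 0.0190 min⁻¹)
    substrate + target ⇌ idle adduct, settled at all times (K = 100 M⁻¹)

The first chemist's concentration effect has its region in the charge of the closed oak flask: oak's answer has moved by 5 points at 0.00786 M below and at 0.132 M above. The age-weighted level stood 0.20 points above larch's figure. With oak's 19.0% in place of Saturday's last reading, the same weighing gives 18.0%, lower than larch's 19.5%.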